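**Retrosynthetic overview**
Locants follow the carbon chain: C1 ester C=O, C2, C3–C6 dioxane carbons, C7–C8 ethylene bridge, C9 ring-B methine, C10=C11 ring-B alkene, C12, C13 ring-fusion CH, C14 CMe2, C15–C17, C18 quaternary ring-fusion carbon.
Enabling feature: the bond C8–C9 is allylic to the ring-B alkene C10=C11. The array C8–C9–C10=C11 therefore becomes the γ,δ-unsaturated retron of an Ireland–Claisen rearrangement once a sacrificial carboxyl group sits on C8. The temporary tether is an ester C11–O bond on the ring-B face that carries the C18 methyl group.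
Disconnections: C8–CO2H (Barton decarboxylation), then C8–C9 ([3,3] shift), then the ester of a ring-B allylic alcohol (fragment 1) with a dioxane propanoic acid (fragment 2).
Fragment 1: rings A and B come preformed from a bought octalone. The sequence is gem-dimethylation, deoxygenation, allylic oxidation, methylation, trans reduction, dehydrogenation and Luche reduction.
Fragment 2: an Evans syn aldol sets C2 and C3. The dioxane, the only ring made in the route, closes by SN2 inversion at C3 of a hydroperoxy ketal, and C6 is set by axial allylation of a peroxycarbenium ion.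

Key step: step 19

Remark on the chemistry: the decalin of the target belongs to the enantiomeric (ent) drimane series, so the (R) form of octalone 1 is needed, and it is taken as commercially available, as are 14 and 16.

Step 1
Reactants: 1 (4aR)-4a-methyl-4,4a,5,6,7,8-hexahydronaphthalen-2(3H)-one
Product: 3 (4aR)-1,1,4a-trimethyl-3,4,4a,5,6,7-hexahydronaphthalen-2(1H)-one, via monomethyl enone 2 (not isolated)
Conditions: KOtBu (3 equiv), MeI (4 equiv), t-BuOH, 25 to 40 °C
Reagents that add atoms: iodomethane CI
Why: Deconjugative double C-alkylation of the thermodynamic dienolate of a 4-en-3-one-type enone (classical gem-dimethylation) puts both methyl groups on C14 and shifts the alkene to C12=C13 without touching the C18 stereocentre.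

Step 2
Reactants: 3 (4aR)-1,1,4a-trimethyl-3,4,4a,5,6,7-hexahydronaphthalen-2(1H)-one
Product: 5 (4aR)-1,1,4a-trimethyl-1,2,3,4,4a,5,6,7-octahydronaphthalene, via hydrazone 4 (not isolated)
Conditions: N2H4·H2O, KOH, diethylene glycol, 130 then 210 °C
Reagents that add atoms: none
Why: Wolff–Kishner reduction (Huang-Minlon variant) removes the hindered C15 ketone, and the C12=C13 alkene cannot move into conjugation because C14 is quaternary.

Step 3
Reactants: 5 (4aR)-1,1,4a-trimethyl-1,2,3,4,4a,5,6,7-octahydronaphthalene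
Product: 6 (4aS)-4a,8,8-trimethyl-4,4a,5,6,7,8-hexahydronaphthalen-2(3H)-one
Conditions: Rh2(cap)4 (cap = caprolactamate, 1 mol %), aq. t-BuOOH (excess), ClCH2CH2Cl, 40 °C
Reagents that add atoms: tert-butyl hydroperoxide CC(C)(C)OO
Why: Rhodium-catalysed allylic oxidation with t-BuOOH, well known for steroidal 5-enes, can only attack C11 because the other allylic positions C14 and C18 are quaternary.

Step 4
Reactants: 6 (4aS)-4a,8,8-trimethyl-4,4a,5,6,7,8-hexahydronaphthalen-2(3H)-one
Product: 8 (4aS)-3,4a,8,8-tetramethyl-4,4a,5,6,7,8-hexahydronaphthalen-2(3H)-one (C3 epimers), via lithium dienolate 7 (not isolated)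
Conditions: LiN(iPr)2 (1.1 equiv), THF, −78 °C; MeI, −78 to −20 °C
Reagents that add atoms: iodomethane CI
Why: Kinetic deprotonation of the enone at the α' carbon C10 and SN2 methylation of the cross-conjugated dienolate installs the future vinylic methyl group, and the C10 configuration is irrelevant because it is lost in step 6.

Step 5
Reactants: 8 (4aS)-3,4a,8,8-tetramethyl-4,4a,5,6,7,8-hexahydronaphthalen-2(3H)-one
Product: 10 (4aS,8aR)-3,4a,8,8-tetramethyloctahydronaphthalen-2(1H)-one (trans-fused; C3 epimers), via lithium enolate 9 (not isolated)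
Conditions: Li, NH3(l)/THF, t-BuOH (1 equiv), −78 °C; solid NH4Cl
Reagents that add atoms: none
Why: Dissolving-metal (Birch-type) enone reduction protonates the β-carbon C13 axially on the face opposite to the C18 methyl group and so sets the trans ring fusion.

Step 6
Reactants: 10 (4aS,8aR)-3,4a,8,8-tetramethyloctahydronaphthalen-2(1H)-one
Product: 11 trimethylsilyl enol ether of 10 with the C10=C11 double bond
Conditions: Me3SiCl, NaI, Et3N, MeCN, 25 to 60 °C
Reagents that add atoms: chlorotrimethylsilane C[Si](C)(C)Cl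
Why: Silylation under equilibrating conditions (Me3SiI made in situ) gives the more substituted enol ether C10=C11, favoured both by the methyl group and by the usual preference of trans-fused 2-decalones to enolise away from the ring fusion.

Step 7
Reactants: 11 trimethylsilyl enol ether of 10
Product: 12 (4aS,8aR)-3,4a,8,8-tetramethyl-4a,5,6,7,8,8a-hexahydronaphthalen-2(1H)-one
Conditions: Pd(OAc)2 (1.05 equiv), MeCN, 25 to 40 °C
Reagents that add atoms: none
Why: Saegusa–Ito oxidation, in which the divalent palladium enolate at C10 undergoes β-hydride elimination towards C9 to give the conjugated endocyclic 2-methyl enone and zerovalent palladium.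

Step 8
Reactants: 12 (4aS,8aR)-3,4a,8,8-tetramethyl-4a,5,6,7,8,8a-hexahydronaphthalen-2(1H)-one
Product: 13 (2R,4aS,8aR)-3,4a,8,8-tetramethyl-1,2,4a,5,6,7,8,8a-octahydronaphthalen-2-ol (OH cis to the angular methyl group)
Conditions: NaBH4, CeCl3·7H2O, MeOH, −78 to 0 °C
Reagents that add atoms: none
Why: Luche 1,2-reduction delivers hydride axially from the face opposite to the C18 methyl group, as with steroidal 1-en-3-ones and carvone, and so sets the pseudoequatorial C11 alcohol cis to that methyl group.

Step 9
Reactants: 14 4-methylpent-4-en-1-ol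
Product: 15 4-methylpent-4-enal
Conditions: TEMPO (cat.), PhI(OAc)2 (1.1 equiv), CH2Cl2, 25 °C
Reagents that add atoms: none
Why: Oxoammonium (TEMPO) oxidation stops cleanly at the volatile aldehyde and does not touch the 1,1-disubstituted alkene.

Step 10
Reactants: 15 4-methylpent-4-enal; 16 (4S)-4-benzyl-3-propanoyl-1,3-oxazolidin-2-one
Product: 18 (4S)-4-benzyl-3-[(2S,3R)-3-hydroxy-2,6-dimethylhept-6-enoyl]-1,3-oxazolidin-2-one, via boron enolate 17 (not isolated)
Conditions: Bu2BOTf, Et3N, CH2Cl2, −78 to 0 °C; 15, −78 to 0 °C; pH 7 buffer, MeOH, H2O2, 0 °C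
Reagents that add atoms: none
Why: Evans syn aldol reaction, in which the Z boron enolate reacts through a closed chair transition state on the face opposite to the benzyl group and sets (2S,3R), that is the final C2 and the C3 carbinol that is to be inverted.

Step 11
Reactants: 18 (4S)-4-benzyl-3-[(2S,3R)-3-hydroxy-2,6-dimethylhept-6-enoyl]-1,3-oxazolidin-2-one
Product: 19 methyl (2S,3R)-3-hydroxy-2,6-dimethylhept-6-enoate
Conditions: NaOMe (1.1 equiv), MeOH, −20 to 0 °C; aq. NH4Cl
Reagents that add atoms: sodium methoxide C[O-].[Na+]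
Why: Methoxide attacks the more electrophilic exocyclic imide carbonyl (transesterification) at low temperature, which frees the auxiliary without retro-aldol cleavage or epimerisation at C2.

Step 12
Reactants: 19 methyl (2S,3R)-3-hydroxy-2,6-dimethylhept-6-enoate
Product: 20 methyl (2S,3R)-2,6-dimethyl-3-[(methylsulfonyl)oxy]hept-6-enoate
Conditions: MsCl, Et3N, CH2Cl2, −10 °C
Reagents that add atoms: methanesulfonyl chloride CS(=O)(=O)Cl
Why: Sulfonylation of the secondary alcohol proceeds at oxygen with retention at C3 and is kept cold and short to avoid E1cB elimination.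

Step 13
Reactants: 20 methyl (2S,3R)-2,6-dimethyl-3-[(methylsulfonyl)oxy]hept-6-enoate
Product: 22 methyl (2S,3R)-6-hydroperoxy-6-methoxy-2-methyl-3-[(methylsulfonyl)oxy]heptanoate (C6 epimers), via carbonyl oxide 21 (not isolated)
Conditions: O3, MeOH/CH2Cl2, −78 °C; N2 purge, no reductant
Reagents that add atoms: ozone [O-][O+]=O; methanol CO
Why: Ozonolysis in methanol, in which the primary ozonide of a 1,1-disubstituted alkene fragments to formaldehyde and ketone oxide 21, which methanol traps as the α-methoxy hydroperoxide, the new C6 centre being a mixture that is erased in step 15.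

Step 14
Reactants: 22 methyl (2S,3R)-6-hydroperoxy-6-methoxy-2-methyl-3-[(methylsulfonyl)oxy]heptanoate
Product: 23 methyl (2S)-2-[(3S)-6-methoxy-6-methyl-1,2-dioxan-3-yl]propanoate (C6 epimers)
Conditions: KOtBu (1.0 equiv), 18-crown-6, THF, 0 °C
Reagents that add atoms: none
Why: Intramolecular 6-exo-tet SN2 alkylation of the hydroperoxide anion, a weak base but strong α-effect nucleophile, displaces the mesylate with inversion and sets (3S) while closing the 1,2-dioxane.

Step 15
Reactants: 23 methyl (2S)-2-[(3S)-6-methoxy-6-methyl-1,2-dioxan-3-yl]propanoate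
Product: 25 methyl (2S)-2-[(3S,6R)-6-allyl-6-methyl-1,2-dioxan-3-yl]propanoate (allyl cis to the C3 side chain), via peroxycarbenium ion 24 (not isolated)
Conditions: allyltrimethylsilane (3 equiv), TiCl4 (1.1 equiv), CH2Cl2, −78 °C
Reagents that add atoms: allyltrimethylsilane C=CC[Si](C)(C)C
Why: Hosomi–Sakurai-type allylation of a peroxyketal, in which TiCl4 ionises the methoxy group to peroxycarbenium ion 24, whose half-chair with the C3 substituent pseudoequatorial is attacked axially, so that the allyl group ends up cis to the C3 side chain as required at C6.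

Step 16
Reactants: 25 methyl (2S)-2-[(3S,6R)-6-allyl-6-methyl-1,2-dioxan-3-yl]propanoate
Product: 27 methyl (2S)-2-[(3S,6S)-6-(3-hydroxypropyl)-6-methyl-1,2-dioxan-3-yl]propanoate, via alkylborane 26 (not isolated)
Conditions: 9-BBN-H, THF, 0 to 25 °C; NaBO3·4H2O, H2O, 25 °C
Reagents that add atoms: sodium perborate [Na+].[Na+].O[B-]1(O)OO[B-](O)(O)OO1
Why: Anti-Markovnikov hydroboration of the terminal alkene with the bulky, chemoselective 9-BBN-H is much faster than any reaction with the ester or the dialkyl peroxide, and perborate oxidises the C–B bond under nearly neutral conditions.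

Step 17
Reactants: 27 methyl (2S)-2-[(3S,6S)-6-(3-hydroxypropyl)-6-methyl-1,2-dioxan-3-yl]propanoate
Product: 29 3-[(3R,6S)-6-[(2S)-1-methoxy-1-oxopropan-2-yl]-3-methyl-1,2-dioxan-3-yl]propanoic acid, via aldehyde 28 (not isolated)
Conditions: TEMPO (cat.), PhI(OAc)2 (2.5 equiv), MeCN/H2O, 25 °C
Reagents that add atoms: water O
Why: TEMPO/PhI(OAc)2 oxidation in aqueous acetonitrile takes the primary alcohol through the aldehyde hydrate to the acid under oxidative, non-basic conditions that leave the peroxide and C2 untouched.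

Step 18
Reactants: 13 (2R,4aS,8aR)-3,4a,8,8-tetramethyl-1,2,4a,5,6,7,8,8a-octahydronaphthalen-2-ol; 29 dioxane propanoic acid
Product: 30 allylic ester of acid 29 and alcohol 13 (C11–O on the face of the C18 methyl group)
Conditions: EDC·HCl, DMAP, CH2Cl2, 0 to 25 °C
Reagents that add atoms: none
Why: Steglich-type carbodiimide esterification acylates the allylic alcohol at oxygen, so that the C11 configuration is retained in the temporary tether.

Step 19
Reactants: 30 allylic ester of acid 29 and alcohol 13
Product: 33 target carrying a carboxyl group at C8 (C8 epimers), via ketene acetal 31 (not isolated), via silyl ester 32 (not isolated)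
Conditions: LiN(iPr)2 (1.1 equiv), Me3SiCl/Et3N (internal quench), THF, −78 °C, then 25 to 65 °C; aq. citric acid
Reagents that add atoms: none
Why: LiN(iPr)2 in the presence of Me3SiCl removes a proton from the unbranched acyl CH2 (C8) and the enolate is silylated at once to ketene acetal 31, which on warming undergoes a concerted suprafacial [3,3] shift (Ireland–Claisen rearrangement) in which C11–O breaks, C8–C9 forms and the ring-B alkene moves from C9=C10 to C10=C11, and work-up hydrolyses silyl ester 32 to 33. The closest known reaction types are Ireland–Claisen rearrangements of cyclohex-2-enyl esters and the Claisen-type angular alkylation of steroidal 4-en-3β-ol derivatives, in which carbon is likewise delivered from a pseudoequatorial C–O bond to the alkene carbon next to a quaternary centre, on the face of the angular methyl group. No ring of the target is closed; the only cyclic array is the transient six-membered pericyclic transition state (chair or boat), reached after ring B flexes at C11/C12 into a boat, which the trans ring fusion allows. C9 is controlled by the C11–O configuration of 13 through 1,3-chirality transfer across one face of ring B, so the side chain ends up cis to the C18 methyl group, the outcome that intermolecular additions to C9 (which come from the opposite face) cannot give, and the new centre at C8 is of no consequence because step 20 erases it. The step needs chemoselective enolisation of the allylic ester in the presence of the C1 methyl ester and the O–O bond: the C8 protons are secondary and unhindered whereas C2–H is tertiary and flanked by the dioxane ring, the base is used in slight excess only at −78 °C with internal silyl quench, and lithium amide enolisations next to dialkyl peroxides are tolerated at this temperature. The position of the alkene and the site of C–C bond formation are fixed by the pericyclic topology, so no isomeric ring-B olefin should arise.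

Step 20
Reactants: 33 target carrying a carboxyl group at C8
Product: 35 methyl (2S)-2-[(3S,6S)-6-methyl-6-{2-[(1R,4aR,8aR)-2,5,5,8a-tetramethyl-1,4,4a,5,6,7,8,8a-octahydronaphthalen-1-yl]ethyl}-1,2-dioxan-3-yl]propanoate, via Barton ester 34 (not isolated)
Conditions: 1-hydroxypyridine-2(1H)-thione, EDC·HCl, DMAP (cat.), CH2Cl2, 0 °C, dark; t-BuSH (excess), visible light, 20 °C
Reagents that add atoms: none
Why: Barton reductive decarboxylation, in which visible-light homolysis of thiohydroxamate ester 34 gives CO2 and the secondary C8 radical, which t-BuSH reduces faster than it can attack the O–O bond (four-membered transition state) or close onto C10=C11, so that the sacrificial carbon and the C8 stereocentre vanish under neutral conditions.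

**Compound list**
1 | (4aR)-4a-methyl-4,4a,5,6,7,8-hexahydronaphthalen-2(3H)-one | C1CCCC2=CC(=O)CC[C@@]12C | starting material
2 | (4aR)-1,4a-dimethyl-4,4a,5,6,7,8-hexahydronaphthalen-2(3H)-one | C1CCCC2=C(C)C(=O)CC[C@@]12C | intermediate
3 | (4aR)-1,1,4a-trimethyl-3,4,4a,5,6,7-hexahydronaphthalen-2(1H)-one | C1CCC=C2C(C)(C)C(=O)CC[C@@]12C | intermediate
4 | hydrazone of 3 | C1CCC=C2C(C)(C)C(=NN)CC[C@@]12C | intermediate
5 | (4aR)-1,1,4a-trimethyl-1,2,3,4,4a,5,6,7-octahydronaphthalene | C1CCC=C2C(C)(C)CCC[C@@]12C | intermediate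
6 | (4aS)-4a,8,8-trimethyl-4,4a,5,6,7,8-hexahydronaphthalen-2(3H)-one | C1CC(=O)C=C2C(C)(C)CCC[C@@]12C | intermediate
7 | lithium cross-conjugated dienolate of 6 | [Li+].C1C=C([O-])C=C2C(C)(C)CCC[C@@]12C | intermediate
8 | (4aS)-3,4a,8,8-tetramethyl-4,4a,5,6,7,8-hexahydronaphthalen-2(3H)-one (C3 epimers) | C1C(C)C(=O)C=C2C(C)(C)CCC[C@@]12C | intermediate
9 | lithium enolate (C11=C12) of 10 | [Li+].C1C(C)C([O-])=C[C@@H]2C(C)(C)CCC[C@@]12C | intermediate
10 | (4aS,8aR)-3,4a,8,8-tetramethyloctahydronaphthalen-2(1H)-one (C3 epimers) | C1C(C)C(=O)C[C@@H]2C(C)(C)CCC[C@@]12C | intermediate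
11 | trimethyl{[(4aS,8aR)-3,4a,8,8-tetramethyl-1,4,4a,5,6,7,8,8a-octahydronaphthalen-2-yl]oxy}silane | C1C(C)=C(O[Si](C)(C)C)C[C@@H]2C(C)(C)CCC[C@@]12C | intermediate
12 | (4aS,8aR)-3,4a,8,8-tetramethyl-4a,5,6,7,8,8a-hexahydronaphthalen-2(1H)-one | C1=C(C)C(=O)C[C@@H]2C(C)(C)CCC[C@@]12C | intermediate
13 | (2R,4aS,8aR)-3,4a,8,8-tetramethyl-1,2,4a,5,6,7,8,8a-octahydronaphthalen-2-ol | C1=C(C)[C@H](O)C[C@@H]2C(C)(C)CCC[C@@]12C | intermediate
14 | 4-methylpent-4-en-1-ol | C=C(C)CCCO | starting material
15 | 4-methylpent-4-enal | C=C(C)CCC=O | intermediate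
16 | (4S)-4-benzyl-3-propanoyl-1,3-oxazolidin-2-one | CCC(=O)N1[C@@H](Cc2ccccc2)COC1=O | starting material
17 | Z dibutylboron enolate of 16 | C/C=C(\OB(CCCC)CCCC)N1[C@@H](Cc2ccccc2)COC1=O | intermediate
18 | (4S)-4-benzyl-3-[(2S,3R)-3-hydroxy-2,6-dimethylhept-6-enoyl]-1,3-oxazolidin-2-one | O=C1OC[C@H](Cc2ccccc2)N1C(=O)[C@@H](C)[C@H](O)CCC(C)=C | intermediate
19 | methyl (2S,3R)-3-hydroxy-2,6-dimethylhept-6-enoate | COC(=O)[C@@H](C)[C@H](O)CCC(C)=C | intermediate
20 | methyl (2S,3R)-2,6-dimethyl-3-[(methylsulfonyl)oxy]hept-6-enoate | COC(=O)[C@@H](C)[C@H](OS(C)(=O)=O)CCC(C)=C | intermediate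
21 | C6 carbonyl oxide from 20 | COC(=O)[C@@H](C)[C@H](OS(C)(=O)=O)CCC(C)=[O+][O-] | intermediate
22 | methyl (2S,3R)-6-hydroperoxy-6-methoxy-2-methyl-3-[(methylsulfonyl)oxy]heptanoate (C6 epimers) | COC(=O)[C@@H](C)[C@H](OS(C)(=O)=O)CCC(C)(OC)OO | intermediate
23 | methyl (2S)-2-[(3S)-6-methoxy-6-methyl-1,2-dioxan-3-yl]propanoate (C6 epimers) | COC(=O)[C@@H](C)[C@@H]1CCC(C)(OC)OO1 | intermediate
24 | cyclic peroxycarbenium ion from 23 | COC(=O)[C@@H](C)[C@@H]1CCC(C)=[O+]O1 | intermediate
25 | methyl (2S)-2-[(3S,6R)-6-allyl-6-methyl-1,2-dioxan-3-yl]propanoate | COC(=O)[C@@H](C)[C@@H]1CC[C@](C)(CC=C)OO1 | intermediate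
26 | B-alkyl-9-borabicyclo[3.3.1]nonane from 25 | COC(=O)[C@@H](C)[C@@H]1CC[C@](C)(CCCB2C3CCCC2CCC3)OO1 | intermediate
27 | methyl (2S)-2-[(3S,6S)-6-(3-hydroxypropyl)-6-methyl-1,2-dioxan-3-yl]propanoate | COC(=O)[C@@H](C)[C@@H]1CC[C@](C)(CCCO)OO1 | intermediate
28 | methyl (2S)-2-[(3S,6R)-6-methyl-6-(3-oxopropyl)-1,2-dioxan-3-yl]propanoate | COC(=O)[C@@H](C)[C@@H]1CC[C@](C)(CCC=O)OO1 | intermediate
29 | 3-[(3R,6S)-6-[(2S)-1-methoxy-1-oxopropan-2-yl]-3-methyl-1,2-dioxan-3-yl]propanoic acid | COC(=O)[C@@H](C)[C@@H]1CC[C@](C)(CCC(=O)O)OO1 | intermediate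
30 | allylic ester of acid 29 and alcohol 13 | COC(=O)[C@@H](C)[C@@H]1CC[C@](C)(CCC(=O)O[C@@H]2C[C@@H]3C(C)(C)CCC[C@@]3(C)C=C2C)OO1 | intermediate
31 | O-trimethylsilyl ketene acetal of 30 | COC(=O)[C@@H](C)[C@@H]1CC[C@](C)(CC=C(O[Si](C)(C)C)O[C@@H]2C[C@@H]3C(C)(C)CCC[C@@]3(C)C=C2C)OO1 | intermediate
32 | trimethylsilyl ester of 33 | COC(=O)[C@@H](C)[C@@H]1CC[C@](C)(CC(C(=O)O[Si](C)(C)C)[C@@H]2C(C)=CC[C@@H]3C(C)(C)CCC[C@@]23C)OO1 | intermediate
33 | target carrying CO2H at C8 (C8 epimers) | COC(=O)[C@@H](C)[C@@H]1CC[C@](C)(CC(C(=O)O)[C@@H]2C(C)=CC[C@@H]3C(C)(C)CCC[C@@]23C)OO1 | intermediate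
34 | N-acyloxypyridine-2-thione (Barton ester) of 33 | COC(=O)[C@@H](C)[C@@H]1CC[C@](C)(CC(C(=O)ON2C=CC=CC2=S)[C@@H]2C(C)=CC[C@@H]3C(C)(C)CCC[C@@]23C)OO1 | intermediate
35 | methyl (2S)-2-[(3S,6S)-6-methyl-6-{2-[(1R,4aR,8aR)-2,5,5,8a-tetramethyl-1,4,4a,5,6,7,8,8a-octahydronaphthalen-1-yl]ethyl}-1,2-dioxan-3-yl]propanoate | COC(=O)[C@@H](C)[C@@H]1CC[C@](C)(CC[C@@H]2C(C)=CC[C@@H]3C(C)(C)CCC[C@@]23C)OO1 | target

Total step count: 20. Longest linear sequence: 12 steps (steps 9 to 20).

**Steps most likely to fail**

Step 19. Three processes may intervene: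
- competing deprotonation at C2 followed by β-elimination of the peroxide (ring opening);
- attack of the amide base on the O–O bond;
- decay of the ketene acetal before the slow, boat-type [3,3] shift takes place.

The fallback keeps the chirality transfer from C11 to C9, but it is base-free and needs no carboxyl group. It sets out from alcohol 13 and allyl dioxane 25 and comes back to the route at target 35.
- Alcohol 13 is converted with ClCO2Me and pyridine into the methyl carbonate F1.
- A Tsuji–Trost amination (Pd(PPh3)4 cat., N-(tert-butoxycarbonylamino)phthalimide, THF) proceeds with net retention at the less hindered terminus C11. It gives the protected allyl hydrazine F2.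
- MeNHNH2 removes the phthaloyl group to give the N-Boc-N-allylhydrazine F3.
- Ozonolysis of 25 in CH2Cl2/pyridine at −78 °C gives the aldehyde F4. This condenses with F3 (MgSO4, CH2Cl2) to the N-Boc-N-allylhydrazone F5.
- Heating F5 with catalytic HNTf2 in diglyme removes the Boc group and triggers the known acid-catalysed [3,3] rearrangement of N-allylhydrazones. The monoalkyl diazene so formed loses N2 and leaves C8 as CH2, which is 35 directly.

Step 14. Two processes may intervene: E1cB loss of methanesulfonate from the β-mesyloxy ester, or sluggish ring closure at the hindered C3. Either would erase the C2/C3 information. The fallback forms the C3–O bond intermolecularly and closes the ring by ketalisation at C6. It sets out from hydroxy ester 19 and comes back at 23.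
- Tf2O and 2,6-lutidine at −78 °C give the triflate F6.
- F6 is displaced at low temperature, with inversion, by the potassium salt of 2-methoxyprop-2-yl hydroperoxide to give the acyclic peroxyketal F7.
- Ozonolysis in CH2Cl2/pyridine gives the methyl ketone F8.
- Catalytic TsOH in MeOH frees the C3 hydroperoxide, which adds to the C6 ketone and is trapped as the cyclic methyl ketal 23.

Step 15. Two processes may intervene: Lewis-acid-induced heterolysis of the O–O bond (Criegee-type fragmentation) outrunning capture by the weakly nucleophilic allylsilane, or poor facial selectivity at C6. The fallback sets out from 23 and comes back at 25.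
- The same cation is generated with catalytic Me3SiOTf at −78 °C. It is captured in a Mukaiyama-type reaction by the far more nucleophilic (vinyloxy)trimethylsilane to give the two-carbon aldehyde F9 (same structure as F4).
- A Wittig methylenation (Ph3P=CH2, THF, −78 °C) then turns F9 into 25.

**Further compounds**
F1 | step 19 | methyl carbonate of alcohol 13 | COC(=O)O[C@@H]1C[C@@H]2C(C)(C)CCC[C@@]2(C)C=C1C
F2 | step 19 | N-Boc-N-(C11-decalinyl)aminophthalimide (N cis to the angular methyl group) | CC(C)(C)OC(=O)N(N1C(=O)c2ccccc2C1=O)[C@@H]1C[C@@H]2C(C)(C)CCC[C@@]2(C)C=C1C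
F3 | step 19 | tert-butyl 1-(C11-decalinyl)hydrazinecarboxylate | CC(C)(C)OC(=O)N(N)[C@@H]1C[C@@H]2C(C)(C)CCC[C@@]2(C)C=C1C
F4 | step 19 | methyl (2S)-2-[(3S,6R)-6-methyl-6-(2-oxoethyl)-1,2-dioxan-3-yl]propanoate | COC(=O)[C@@H](C)[C@@H]1CC[C@](C)(CC=O)OO1
F5 | step 19 | N-Boc-N-allylhydrazone of F4 and F3 | COC(=O)[C@@H](C)[C@@H]1CC[C@](C)(C/C=N/N(C(=O)OC(C)(C)C)[C@@H]2C[C@@H]3C(C)(C)CCC[C@@]3(C)C=C2C)OO1
F6 | step 14 | methyl (2S,3R)-2,6-dimethyl-3-{[(trifluoromethyl)sulfonyl]oxy}hept-6-enoate | COC(=O)[C@@H](C)[C@H](OS(=O)(=O)C(F)(F)F)CCC(C)=C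
F7 | step 14 | methyl (2S,3S)-3-[(2-methoxypropan-2-yl)peroxy]-2,6-dimethylhept-6-enoate | COC(=O)[C@@H](C)[C@@H](OOC(C)(C)OC)CCC(C)=C
F8 | step 14 | methyl (2S,3S)-3-[(2-methoxypropan-2-yl)peroxy]-2-methyl-6-oxoheptanoate | COC(=O)[C@@H](C)[C@@H](OOC(C)(C)OC)CCC(C)=O
F9 | step 15 | methyl (2S)-2-[(3S,6R)-6-methyl-6-(2-oxoethyl)-1,2-dioxan-3-yl]propanoate | COC(=O)[C@@H](C)[C@@H]1CC[C@](C)(CC=O)OO1
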